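The earlier runs and the new flask are calculated with made-up constants.

The steps thought possible turn one starting material into one target, and starting material comes from the solid substrate, so target in these flasks stays within the charge of solid substrate. The question is how fast that charge passes into target.

| flask | solid substrate | transfer agent | gas | initiator | temperature | remark | time |
|---|---|---|---|---|---|---|---|
| theta | 0.60 M | 0.040 M | 98 mM (held) | 56 mM | 110 °C | run made earlier |  |
| teal | 0.40 M | 0.0120 M | 98 mM (held) | 56 mM | 110 °C |  | 12 min |
| blue | 0.40 M | 0.0400 M | 98 mM (held) | 56 mM | 110 °C |  | 50 min |

theta run (percent of the solid substrate charged)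

| time / min | target / % |
|---|---|
| 1.33 | 2.2 |
| 3.00 | 3.6 |
| 6.00 | 6.7 |
| 10.0 | 11.9 |
| 12.0 | 14.2 |
| 20.0 | 24.0 |

(readings scatter by 0.5 percentage points)

- in percentages every species weighs as the solid substrate in it: one ended chains counts as two
- as a solid, counted per litre of solution: solid substrate
- at the start none of reagent is dissolved
- steps thought possible: starting material + second chain carrier -> released group + first chain carrier; 2 first chain carrier -> ended chains; solid substrate <-> starting material; gas <-> reagent; 2 idle radical -> ended radicals; transfer agent + first chain carrier -> side product + idle radical; initiator -> 2 initiating radical; starting material + initiating radical -> capped initiator + first chain carrier; reagent + first chain carrier -> target + second chain carrier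
- at the start none of the solid substrate is in solution
- what has only dissolved of solid substrate counts as not reacted
- no earlier run changes the charge of transfer agent; that part of a forecast is a guess

- the winner by amount of target, in percent of the solid substrate charged; "neither" if no more than 2 percentage points parts them (teal / blue / neither)
- how much target is there at the end, in percent of the solid substrate charged: teal
- how much target is there at the end, in percent of the solid substrate charged: blue

Take first the main step: the chain carriers turn dissolved starting material and reagent into target, while the standing solid supplies the solution and the held gas supplies reagent. The theta readings then read as a zero-order stretch, giving 7.14 mM min⁻¹ up to 10.0 min and 7.26 mM min⁻¹ after it, about the same rate. Its last reading gives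

feed rate = target at last reading / time = 7.20 mM min⁻¹

This feed rate, the molar amount of target appearing per minute while solid stands, I take as independent of the charge, which gives my own first round:

teal: feed rate × time / charge = 21.6 %

blue: feed rate × time / charge = 90.0 %

Going round once more, I put the blue answer back: at this feed rate the blue solid lasts 55.6 min by my reckoning, longer than the blue time of 50 min, so in this estimate the premise of standing solid holds and the figure stays. Adding the transfer agent leaves my blue figure as it stands: the blue charge of 0.0400 M equals the theta charge of 0.040 M, so I take the feed rate to carry it already. Teal has a third of that charge, which no earlier run tests, so my teal figure is a guess on that point. Initiator decay and chain ending are inside the theta readings up to 20.0 min, so I leave the number as it is, but blue runs 2.50 times as long as those readings, and past them the feed rate is an extrapolation. So my reckoning puts more target in blue than in teal.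

The forecast also names blue, but differs from my figures with 30 % for teal and 70 % for blue, the blue figure on these grounds: “Substrate is also lost to capped initiator and side product, and the initiator decays”.

The flasks give 22.6 % in teal and 93.7 % in blue, so the winner is blue.

    starting material + second chain carrier → released group + first chain carrier (k = 3500 M⁻¹ s⁻¹, Ea = 36.0 kJ mol⁻¹)
    2 first chain carrier → ended chains (k = 3.00 × 10⁸ M⁻¹ s⁻¹, Ea = 9.00 kJ mol⁻¹)
    solid substrate ⇌ starting material, rate k3*(cs3 - [starting material]) while solid is left; crystals form when [starting material] > cs3 (solubility = 38.0 mM, k = 0.00340 s⁻¹)
    gas ⇌ reagent, rate k4*(csat - [reagent]) (kL = 0.00520 s⁻¹)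
    2 idle radical → ended radicals (k = 3.30 × 10⁶ M⁻¹ s⁻¹, Ea = 14.0 kJ mol⁻¹)
    transfer agent + first chain carrier → side product + idle radical (kL = 6400 M⁻¹ s⁻¹, Ea = 18.0 kJ mol⁻¹)
    initiator → 2 initiating radical (k = 0.00130 s⁻¹, Ea = 117 kJ mol⁻¹)
    starting material + initiating radical → capped initiator + first chain carrier (k = 54000 M⁻¹ s⁻¹, Ea = 37.0 kJ mol⁻¹)
    reagent + first chain carrier → target + second chain carrier (k = 1.10 × 10⁵ M⁻¹ s⁻¹, Ea = 23.0 kJ mol⁻¹)
    (constants at 110 °C)

In blue, 3.10 % of the solid substrate still stands at 50.0 min beside 2.97 % of side product, and target has appeared there at an average of 7.49 mM min⁻¹ against the feed rate of 7.20 mM min⁻¹. The same feed rate, put on the neighbour of blue charged with 1.0 M of solid substrate and held for 50 min, gives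

feed rate × time / charge = 36.0 %

and that neighbour holds 37.5 % of target.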